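**Plan**

Enabling feature: C1 of ring A (the tetrasubstituted arene) and C1 of ring C (3-hydroxyphenyl) are linked by a bare CH2–CH2 bridge. That bridge is a vinyl group that has taken up one aryl nucleophile and one aryl electrophile.
Cuts, in order: one O–CH3 bond on each of the three rings; the ring-A benzylic C–H of the bridge (back to C–B); both aryl–carbon bonds of the bridge together; the CH2–ring B bond of the diarylmethane.
Forward: no ring is built and all three arenes are bought. Ring A is joined to ring B by Grignard addition and deoxygenation, then to ring C through the vinyl unit in one operation. Boron is then replaced by hydrogen and the phenols are freed.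
Ring A keeps two equivalent methoxy groups until the last step, so no regiochemical choice arises earlier.
Stereochemistry: the target has none; the two sp3 centres that appear in passing are racemic and both end as CH2.

Key step: step 5

Remark: the target is achiral (no stereocentre, no axis, no double-bond geometry), so there is only one form to make and no enantioselective step is called for.

**Route**

Step 1
Reactants: 1 4-bromo-2,6-difluorobenzaldehyde
Product: 3 4-bromo-2,6-dimethoxybenzaldehyde, via 4-bromo-2-fluoro-6-methoxybenzaldehyde 2 (not isolated)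
Conditions: NaOMe (3 equiv), MeOH, reflux
Reagents that add atoms: sodium methoxide, C[O-].[Na+]
Why: Two consecutive nucleophilic aromatic substitutions (SNAr), in which each fluoride sits ortho to the formyl acceptor and is a far better SNAr leaving group than the para bromide, so both C–F bonds should become C–OMe while C–Br stays.

Step 2
Reactants: 3 4-bromo-2,6-dimethoxybenzaldehyde; 4 4-bromoanisole
Product: 6 (4-bromo-2,6-dimethoxyphenyl)(4-methoxyphenyl)methanol (racemic), via 4-methoxyphenylmagnesium bromide 5 (not isolated)
Conditions: 4, Mg, cat. I2, THF, reflux; then 3, THF, 0 °C → rt; sat. aq. NH4Cl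
Reagents that add atoms: magnesium, [Mg] (held only in 5; none of it remains in 6)
Why: Grignard formation followed by 1,2-addition to a non-enolisable aldehyde, which at 0 °C is much faster than any magnesium–bromine exchange at the aryl bromide of 3; the new carbinol centre is racemic and is removed in step 3.

Step 3
Reactants: 6 (4-bromo-2,6-dimethoxyphenyl)(4-methoxyphenyl)methanol
Product: 7 5-bromo-1,3-dimethoxy-2-(4-methoxybenzyl)benzene
Conditions: Et3SiH (3 equiv), TFA, CH2Cl2, 0 °C
Reagents that add atoms: none
Why: Ionic hydrogenation (silane deoxygenation), in which acid ionises the carbinol to a diarylmethyl cation stabilised by three ortho/para methoxy groups and triethylsilane traps it by hydride transfer, while the aryl bromide and the methyl ethers are inert.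

Step 4
Reactants: 8 3-methoxyphenol
Product: 9 3-methoxyphenyl trifluoromethanesulfonate
Conditions: Tf2O, pyridine, CH2Cl2, 0 °C → rt
Reagents that add atoms: trifluoromethanesulfonic anhydride, O=S(=O)(OS(=O)(=O)C(F)(F)F)C(F)(F)F
Why: O-Sulfonylation of a phenol with triflic anhydride, the standard way to make a cross-coupling electrophile whose counter-ion binds only weakly to palladium.

Step 5
Reactants: 7 5-bromo-1,3-dimethoxy-2-(4-methoxybenzyl)benzene; 9 3-methoxyphenyl trifluoromethanesulfonate; 10 vinylboronic acid pinacol ester
Product: 13 2-{1-[3,5-dimethoxy-4-(4-methoxybenzyl)phenyl]-2-(3-methoxyphenyl)ethyl}-4,4,5,5-tetramethyl-1,3,2-dioxaborolane (racemic), via aryllithium 11 (not isolated), via lithium aryl(vinyl)borate 12 (not isolated)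
Conditions: 7, t-BuLi (2.0 equiv), THF, −78 °C; 10, −78 °C → rt; then KOTf (2 equiv), 9, Pd(OAc)2 (cat.), 1,1'-bis(dicyclohexylphosphino)ferrocene (cat.), THF, 60 °C
Reagents that add atoms: tert-butyllithium, [Li]C(C)(C)C (supplies the lithium of 11 and 12; nothing of it remains in 13)
Why: Bromine–lithium exchange turns 7 into aryllithium 11, which adds to the vacant boron orbital of 10 to give the tetracoordinate vinylborate 12; the exchange is kept at −78 °C and 10 is added at once so that 11 has no time to abstract a proton from the doubly benzylic CH2. Oxidative addition of 9 to Pd(0) gives a cationic arylpalladium(II) species that binds the vinyl π bond of 12 and induces a 1,2-metallate shift, in which the ring-A aryl moves from boron to the boron-bearing carbon while palladium bonds to the terminal carbon; reductive elimination then joins that CH2 to the 3-methoxyphenyl group. The closest known reaction type is this one itself, the palladium-catalysed conjunctive cross-coupling of aryl(vinyl)boron ate complexes with aryl triflates. No ring is closed, and the single new stereocentre (the C–B carbon) is formed as a racemate because the ligand is achiral, which is harmless because step 6 turns it into CH2. The selectivity needed is metallate shift over direct boron-to-palladium aryl transfer (biaryl formation) and over β-hydride elimination of the alkylpalladium intermediate. It is secured by the weakly bound triflate, by KOTf (which takes the bromide left by the exchange out of solution as KBr), by the wide-bite-angle, electron-rich ferrocenyl bisphosphine, and by a migrating aryl group that bears hydrogen at both ortho positions.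

Step 6
Reactants: 13 2-{1-[3,5-dimethoxy-4-(4-methoxybenzyl)phenyl]-2-(3-methoxyphenyl)ethyl}-4,4,5,5-tetramethyl-1,3,2-dioxaborolane
Product: 14 1,3-dimethoxy-2-(4-methoxybenzyl)-5-[2-(3-methoxyphenyl)ethyl]benzene
Conditions: TBAF·3H2O (3 equiv), toluene, 60–80 °C, Ar
Reagents that add atoms: none
Why: Fluoride-promoted protodeboronation of a benzylic boronic ester, in which fluoride adds to boron and the resulting ate complex passes its benzylic carbon (incipient negative charge stabilised by ring A and its two inductively withdrawing meta-methoxy groups) to a proton of the hydrate water, so the stereocentre becomes a CH2 group.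

Step 7
Reactants: 14 1,3-dimethoxy-2-(4-methoxybenzyl)-5-[2-(3-methoxyphenyl)ethyl]benzene
Product: 15 2-(4-hydroxybenzyl)-5-[2-(3-hydroxyphenyl)ethyl]-3-methoxyphenol (CNP0112925.0)
Conditions: NaSEt (10 equiv), DMF, 150 °C, Ar; then 1 M HCl
Reagents that add atoms: none
Why: Nucleophilic aryl methyl ether cleavage by thiolate (SN2 at the methyl carbon), in which rings B and C each lose their only methyl and ring A loses one of its two equivalent methyls; the phenoxide so formed makes the remaining ring-A aryloxide too poor a leaving group (the known basis of selective mono-demethylation of resorcinol dimethyl ethers), so all partly cleaved species should funnel to 15.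

**Compound list**

1 | 4-bromo-2,6-difluorobenzaldehyde | O=Cc1c(F)cc(Br)cc1F | starting material
2 | 4-bromo-2-fluoro-6-methoxybenzaldehyde (formed in situ) | COc1cc(Br)cc(F)c1C=O | intermediate
3 | 4-bromo-2,6-dimethoxybenzaldehyde | COc1cc(Br)cc(OC)c1C=O | intermediate
4 | 4-bromoanisole | COc1ccc(Br)cc1 | starting material
5 | 4-methoxyphenylmagnesium bromide (formed in situ) | COc1ccc([Mg]Br)cc1 | intermediate
6 | (4-bromo-2,6-dimethoxyphenyl)(4-methoxyphenyl)methanol, racemic | COc1ccc(C(O)c2c(OC)cc(Br)cc2OC)cc1 | intermediate
7 | 5-bromo-1,3-dimethoxy-2-(4-methoxybenzyl)benzene | COc1ccc(Cc2c(OC)cc(Br)cc2OC)cc1 | intermediate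
8 | 3-methoxyphenol | COc1cccc(O)c1 | starting material
9 | 3-methoxyphenyl trifluoromethanesulfonate | COc1cccc(OS(=O)(=O)C(F)(F)F)c1 | intermediate
10 | vinylboronic acid pinacol ester | C=CB1OC(C)(C)C(C)(C)O1 | starting material
11 | 3,5-dimethoxy-4-(4-methoxybenzyl)phenyllithium (formed in situ) | [Li]c1cc(OC)c(Cc2ccc(OC)cc2)c(OC)c1 | intermediate
12 | lithium [3,5-dimethoxy-4-(4-methoxybenzyl)phenyl](vinyl)(pinacolato)borate (formed in situ) | [Li+].C=C[B-]1(c2cc(OC)c(Cc3ccc(OC)cc3)c(OC)c2)OC(C)(C)C(C)(C)O1 | intermediate
13 | 2-{1-[3,5-dimethoxy-4-(4-methoxybenzyl)phenyl]-2-(3-methoxyphenyl)ethyl}-4,4,5,5-tetramethyl-1,3,2-dioxaborolane, racemic | COc1ccc(Cc2c(OC)cc(C(Cc3cccc(OC)c3)B3OC(C)(C)C(C)(C)O3)cc2OC)cc1 | intermediate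
14 | 1,3-dimethoxy-2-(4-methoxybenzyl)-5-[2-(3-methoxyphenyl)ethyl]benzene | COc1ccc(Cc2c(OC)cc(CCc3cccc(OC)c3)cc2OC)cc1 | intermediate
15 | 2-(4-hydroxybenzyl)-5-[2-(3-hydroxyphenyl)ethyl]-3-methoxyphenol, achiral | COc1cc(CCc2cccc(O)c2)cc(O)c1Cc1ccc(O)cc1 | target

**Step count**

Total step count: 7.
Longest linear sequence: 6 steps (steps 1, 2, 3, 5, 6, 7, from 1 to 15). Step 4 is a one-step side branch.

**Steps most likely to fail**

1. Step 5.
- What may go wrong: direct aryl transfer from boron to palladium may outrun the metallate shift. Residual bromide may shut down the cationic palladium pathway. The aryllithium may be quenched by proton transfer from the doubly benzylic CH2 before it reaches boron.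
- Fallback: the same two bonds are made one after the other from the same three building blocks, setting out from 7.
- Suzuki–Miyaura vinylation of 7 with 10 (PdCl2(dppf), K2CO3, dioxane/H2O, 90 °C) should give 1,3-dimethoxy-2-(4-methoxybenzyl)-5-vinylbenzene F1.
- Anti-Markovnikov hydroboration with 9-BBN-H (THF, rt) should give 9-{2-[3,5-dimethoxy-4-(4-methoxybenzyl)phenyl]ethyl}-9-borabicyclo[3.3.1]nonane F2.
- F2 is coupled in the same flask with triflate 9 (PdCl2(dppf), K3PO4, THF/H2O, 65 °C; B-alkyl Suzuki–Miyaura coupling).
- The fallback comes back to the route at 14 and makes step 6 unnecessary.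

2. Step 6.
- What may go wrong: the C–B bond of a secondary benzylic boronate may cleave only sluggishly, because the developing carbanion is stabilised by one arene only. Slow cleavage leaves room for air oxidation of the boronate.
- Fallback: boron is exchanged for oxygen and the oxygen is then removed reductively, setting out from 13.
- Oxidation of 13 (H2O2, NaOH, THF, 0 °C) should give racemic 1-[3,5-dimethoxy-4-(4-methoxybenzyl)phenyl]-2-(3-methoxyphenyl)ethanol F3.
- Hydrogenolysis of the benzylic C–O bond of F3 (H2, Pd/C, EtOH, cat. HCl) follows.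
- Direct C–O cleavage and acid-induced dehydration followed by alkene hydrogenation lead to the same product, so the fallback comes back to the route at 14.

3. Step 7.
- What may go wrong: cleavage may stall on the least activated ring (the para-alkyl anisole, ring B). If forced, it may begin to erode the second ring-A methyl ether. Under-cleaved and over-cleaved phenols of similar polarity would then build up.
- Fallback: the ring-A oxygens are differentiated at the aldehyde stage, and every future phenol is carried as a benzyl ether. The end game then becomes a hydrogenolysis that cannot touch the methyl ether. It sets out from 3.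
- BCl3 (1.1 equiv, CH2Cl2, −78 → 0 °C) cleaves one methoxy group through chelation to the neighbouring formyl oxygen and should give 4-bromo-2-hydroxy-6-methoxybenzaldehyde F4.
- Benzylation (BnBr, K2CO3, DMF) gives 2-(benzyloxy)-4-bromo-6-methoxybenzaldehyde F5.
- Addition of commercial 4-(benzyloxy)phenylmagnesium bromide gives racemic [2-(benzyloxy)-4-bromo-6-methoxyphenyl][4-(benzyloxy)phenyl]methanol F6.
- Et3SiH/TFA at 0 °C gives 1-(benzyloxy)-2-[4-(benzyloxy)benzyl]-5-bromo-3-methoxybenzene F7.
- Commercial 3-(benzyloxy)phenol is converted with Tf2O/pyridine into 3-(benzyloxy)phenyl trifluoromethanesulfonate F8.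
- Under the conditions of step 5, F7 passes through 3-(benzyloxy)-4-[4-(benzyloxy)benzyl]-5-methoxyphenyllithium F9 and, after addition of 10, through the lithium aryl(vinyl)(pinacolato)borate F10.
- F10 couples with F8 to the racemic benzylic pinacol boronate F11.
- TBAF·3H2O then gives the tribenzyl ether F12 of the target.
- Hydrogenolysis (H2, Pd/C, EtOAc/MeOH, rt) removes the three benzyl groups and comes back to the route at 15.

**Further compounds**

F1 | step 5 | 1,3-dimethoxy-2-(4-methoxybenzyl)-5-vinylbenzene | C=Cc1cc(OC)c(Cc2ccc(OC)cc2)c(OC)c1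
F2 | step 5 | 9-{2-[3,5-dimethoxy-4-(4-methoxybenzyl)phenyl]ethyl}-9-borabicyclo[3.3.1]nonane | COc1ccc(Cc2c(OC)cc(CCB3C4CCCC3CCC4)cc2OC)cc1
F3 | step 6 | 1-[3,5-dimethoxy-4-(4-methoxybenzyl)phenyl]-2-(3-methoxyphenyl)ethanol, racemic | COc1ccc(Cc2c(OC)cc(C(O)Cc3cccc(OC)c3)cc2OC)cc1
F4 | step 7 | 4-bromo-2-hydroxy-6-methoxybenzaldehyde | COc1cc(Br)cc(O)c1C=O
F5 | step 7 | 2-(benzyloxy)-4-bromo-6-methoxybenzaldehyde | COc1cc(Br)cc(OCc2ccccc2)c1C=O
F6 | step 7 | [2-(benzyloxy)-4-bromo-6-methoxyphenyl][4-(benzyloxy)phenyl]methanol, racemic | COc1cc(Br)cc(OCc2ccccc2)c1C(O)c1ccc(OCc2ccccc2)cc1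
F7 | step 7 | 1-(benzyloxy)-2-[4-(benzyloxy)benzyl]-5-bromo-3-methoxybenzene | COc1cc(Br)cc(OCc2ccccc2)c1Cc1ccc(OCc2ccccc2)cc1
F8 | step 7 | 3-(benzyloxy)phenyl trifluoromethanesulfonate | O=S(=O)(Oc1cccc(OCc2ccccc2)c1)C(F)(F)F
F9 | step 7 | 3-(benzyloxy)-4-[4-(benzyloxy)benzyl]-5-methoxyphenyllithium | [Li]c1cc(OC)c(Cc2ccc(OCc3ccccc3)cc2)c(OCc2ccccc2)c1
F10 | step 7 | lithium {3-(benzyloxy)-4-[4-(benzyloxy)benzyl]-5-methoxyphenyl}(vinyl)(pinacolato)borate | [Li+].C=C[B-]1(c2cc(OC)c(Cc3ccc(OCc4ccccc4)cc3)c(OCc3ccccc3)c2)OC(C)(C)C(C)(C)O1
F11 | step 7 | 2-{1-[3-(benzyloxy)-4-[4-(benzyloxy)benzyl]-5-methoxyphenyl]-2-[3-(benzyloxy)phenyl]ethyl}-4,4,5,5-tetramethyl-1,3,2-dioxaborolane, racemic | COc1cc(C(Cc2cccc(OCc3ccccc3)c2)B2OC(C)(C)C(C)(C)O2)cc(OCc2ccccc2)c1Cc1ccc(OCc2ccccc2)cc1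
F12 | step 7 | 1-(benzyloxy)-2-[4-(benzyloxy)benzyl]-5-{2-[3-(benzyloxy)phenyl]ethyl}-3-methoxybenzene | COc1cc(CCc2cccc(OCc3ccccc3)c2)cc(OCc2ccccc2)c1Cc1ccc(OCc2ccccc2)cc1
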